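The numbers of this flask belong to no real substance.

If D went to G and nowhere else, the 0.780 M charged would cover the 0.65 M of G, and with that remark the meeting on this flask opened.

G 0.65 M; D 0.780 M; time 30 h

    G + D → G.D (k1 = 0.34 /M/h)
    G + D → X (k2 = 0.57 /M/h)
    G + D → E (k3 = 0.030 /M/h)
    D → J (k4 = 0.20 /h)
    L ⇌ G.D, rate k5*(cs5 - [G.D]) while solid is left; crystals form when [G.D] > cs5 (cs5 = 22 mM, k5 = 2.2 /h)

- what is said of G.D includes L
- L is a solid; its amount is given per volume of the solution
- run time (flask): 30 h

1. amount of G.D and L together at 30 h, in percent of the G charged
2. the change that raises the amount of G.D and L together at 30 h, in percent of the G charged most ("none" if none brings more than 2 percentage points) (south / south-west / west / none)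
3. amount of G.D and L together at 30 h, in percent of the G charged, after west

- south: doubling the solubility in step 5, all else as stated
- south-west: doubling the dissolution coefficient of step 5, all else as stated
- west: doubling the amount of D, all else as stated

The first speaker argued that the G + D steps share one rate form, so that a fixed share f, the constant of the step to G.D over the sum of the three constants, of the G consumed becomes G.D, here 36.2%, and that crystals merely move it between solution and L, so south and south-west were struck off.

The second speaker objected that D also decays to J, and proposed computing that loss as a correction to the main balance: κ, the constant of the step to J over the same sum, 0.213 M, is the leak concentration, the level of G at which D goes equally to J and to G, and while G falls from its charge Gc to G, the J formed is κ ln(Gc/G).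

Trying a quarter of G left, she found a correction of 0.295 M, which with the 0.488 M of G consumed claims 0.783 M of D, so the trial balances the charge and y comes to 27.1%. The half-life of D by the step to J, 3.47 h, is shorter than the 30 h allowed, so the meeting took the balance as the reading.

For west, the same balance puts G near 0.00902 M, giving 35.7%, a gain of 8.6 percentage points against a margin of 2 points, and the meeting chose west.

The forecast gives 27.1%, west and 35.7%, holding that “Crystallisation only moves material between G.D and L”.

The simulation gives 27.1%, west with 8.6 points against 0 points for south and 0 points for south-west, and 35.7%.

In this flask D, the limiting reagent, stands at 0% of its charge at 30.0 h, with 25.2% of G left and 0.294 M of J, close to the correction of 0.295 M. Taking the step to J away lifts the answer from 27.1% to 36.0%, close to f, so the leak is a part of the shortfall, worth 8.9 points, less than the 23 points gained by taking away the step to X, which is itself 32% of what is missing.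

In the neighbour flask with 0.31 M of D, letting a third of G react costs 0.0864 M through κ, and with the 0.217 M of G consumed that claims 0.303 M of D, which gives about 12.1%. The computed flask holds 12.3%, with 65.9% of G left.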